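## Structural features

The target is a tetrahydrofuran lignan: an oxolane ring (O1, C2, C3, C4, C5) with a 3,4-dimethoxyphenyl (veratryl) group on C2, a methyl group (C7) on C3 and, on C4, an exocyclic secondary carbinol carbon C6 that bears the second veratryl group; C5 is the only ring CH2. Four stereocentres stand in a row, C2 (S), C3 (S), C4 (R) and C6 (R). In the ring the C2 aryl is trans to the C3 methyl, and the methyl is cis to the C4 side chain. Both benzylic C–O bonds (C2–O1 and C6–OH) are activated by a para-methoxy group and ionise easily under acid. The constitution is almost symmetric about the C3–C4 bond, so an ionised C6 can be captured by an oxygen on C7 and an ionised C2 by the arene on C6. The real difficulty is the acyclic stereocentre C6 next to the ring stereocentre C4, together with the crowded 3,4-cis relation. The key step uses the 1,3-relation between the donor carbon C6 and C3: C3 can carry two acceptors (C2 as an aroyl carbonyl, C7 as a lactone carbonyl tied through oxygen to C5), so C3, C4 and C6 can be held as a donor–acceptor cyclopropane fused to a γ-lactone. Opening C3–C6 with an oxygen nucleophile under inversion turns E-alkene geometry into the C4/C6 relation, and C3 can then relax to the trans lactone, which is the 3,4-cis arrangement of the final ring.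

## Logic of the disconnections

12 to 11: no skeletal bond is cut; the O–H at C6 is exchanged for O–Si. The reason is that a free C6 carbinol cannot be present while C2 is ionised, because a second ring would close. The gain is that the C2–O1 bond can now be cut without interference. The demand is a removal under basic, non-ionising conditions.

11 to 10 to 9: the C7–H bond is traced back to a C7–O bond. This identifies the methyl carbon as a former carbonyl carbon, which is what lets C3 carry two acceptors earlier. The gain is an oxygen handle at C7; the demand is a hydride displacement at a β-branched primary carbon that leaves the silyl ether alone.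

9 to 8: O1–C2 is cut. It is the benzylic C–O bond of the ring and forms by ionisation, so the configuration at C2 need not be carried through the route. The ring and one stereocentre disappear. The forward closure must ionise only C2, use the C5 hydroxyl (five-membered ring) and place the aryl trans to the C3 substituent.

8 to 7: the C–H bonds at C2, C5 and C7 that hydride delivered are removed and the C7–O–C5 ester bond is restored. In 7, C3 lies between a ketone and a lactone carbonyl and is epimerisable, so its configuration follows from thermodynamics (trans lactone). The demand is a complete reduction without silyl migration.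

7 to 6 to 5: the C6–O bond is cut and C6 is joined to C3. The 1,3-relation between the C6 oxygen and the doubly activated C3 is the retron of a homo-conjugate addition. C4 and C6 are now held in a rigid bicycle, and C3 becomes quaternary and unambiguous. The forward opening must go with inversion at C6; it was checked that the (1S,5R,6S) antipode of 5 is the one that maps onto 12.

5 to 4: C3–C4 and C3–C6 are cut (carbene plus alkene). Two rings and three stereocentres are removed at once and the whole carbon skeleton becomes an acyclic ester. The forward step needs face selectivity from a chiral catalyst and retention of the E geometry.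

4 to 3 to 1 and 2: the C=N2 unit goes back to CH2, and the ester C–O bond is cut to two catalogue compounds. The demand is a neutral esterification that spares the electron-rich allylic alcohol, and a diazo-transfer reagent with a good safety record.

## Other disconnections considered

Alternative 1: The ring is cut at C5–C4 and C2–C3, leaving a carbonyl ylide (C2, O1, C5) and the C3=C4 alkene of a butenolide whose acetal carbon is the future C6 and whose carbonyl carbon is the future C7. Forward, CsF would desilylate 4-{chloro[(trimethylsilyl)methoxy]methyl}-1,2-dimethoxybenzene A2 with loss of chloride. The ylide would add to (5S)-5-[(1S,2R,5S)-menthyloxy]furan-2(5H)-one A1 on the face away from the acetal substituent, giving the cis-fused cycloadduct A3.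
- In its favour: the oxolane ring and C2, C3 and C4 appear in one step; the 3,4-cis relation is guaranteed by the ring fusion; the absolute configuration comes from a crystalline auxiliary; no diazo compound or precious metal is needed. On hazard, cost and direct setting of C2 it is the equal or the better of the chosen plan.
- Against it: A3 carries no information about C6. The acetal would have to be unmasked and take up an aryl-metal reagent with only the neighbouring ring to steer the addition.
- The lactone carbonyl still needs the same reduction, sulfonylation and hydride sequence as in the chosen plan.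
- The exo position of the aryl rests on an exo/endo preference that nothing in A1 enforces; A2 is an α-chloro ether of a very electron-rich aldehyde and would be hard to handle; the menthyl group encoded in A3 is the (1S,2R,5S) antipode, the less common one.
- Comparison: about two steps to each of A1 and A2, the cycloaddition and about five steps after it give a length close to that of the chosen plan. The hardest stereocentre, C6, is left to substrate control, whereas the chosen plan fixes C4 and C6 by one stereospecific pair of events.

Alternative 2: C4–C3 and, formally, the bond from C6 to the methyl carbon are cut; the latter is made in the key step and broken again later. Forward, 3-{[(1S)-1-(3,4-dimethoxyphenyl)prop-2-en-1-yl]oxy}-N,N-dimethylpropanamide A4 would be activated with Tf2O and collidine. The keteniminium ion would add to the vinyl group in a [2+2] sense and hydrolysis would give the bicyclic cyclobutanone (1S,2S,5R)-2-(3,4-dimethoxyphenyl)-3-oxabicyclo[3.2.0]heptan-6-one A5. An aryl-metal reagent would then add to the carbonyl carbon (C6); a metal-mediated β-carbon elimination would cleave the bond from C6 to the CH2 carbon, giving the C3 methyl and a C6 aryl ketone; a last reduction would set C6.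
- In its favour: the 3,4-cis relation is locked by ring fusion, the methyl group arises without any deoxygenation, C2 comes from a simple enantioenriched allylic alcohol, and the count is about eight steps. In redox and step economy it is better than the chosen plan, and in securing 3,4-cis it is its equal.
- Against it: Tf2O would meet a doubly activated (benzylic and allylic) ether and two electron-rich arenes, so ionisation of C2–O and arene acylation would compete.
- The cyclobutanol must open towards the primary carbon and not towards C4, which excludes radical β-scission.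
- C6 is made last, by reduction of a ketone whose α-carbon C4 is cis to the methyl and can epimerise.
- Comparison: the chosen plan is about two steps longer but derives C4 and C6 from one alkene geometry and leaves only C2 to a thermodynamic preference.

Alternative 3: Only C3–C4 is cut, with the methyl C–H added in the same step. Forward, a palladium hydride formed from Pd(OAc)2 and a silane would add to the aryl alkyne of 4-[(1S)-1-{[3-(3,4-dimethoxyphenyl)prop-2-yn-1-yl]oxy}prop-2-en-1-yl]-1,2-dimethoxybenzene A6. The vinylpalladium species would insert the vinyl group in a 5-exo closure and the silane would reduce the CH2–Pd bond, giving (2S,3S,4Z)-2-(3,4-dimethoxyphenyl)-4-[(3,4-dimethoxyphenyl)methylidene]-3-methyloxolane A7.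
- In its favour: it is the shortest plan (about three steps to A6, the cyclisation, then functionalisation of the alkene), and the methyl is delivered at the right oxidation level. In step economy it is clearly better than the chosen plan.
- Against it: A6 is an allylic and benzylic ether that zerovalent palladium can ionise to an allyl complex, and C3 depends on 1,2-induction from C2 during insertion.
- A7 does not lead to 12 by one hydroboration. Syn addition of H and boron to the Z alkene from the face anti to the C3 methyl would set C4 correctly but would give C6 with the S configuration, because 12 corresponds to syn addition to the E isomer. An inversion or an oxidation and reduction at C6 would have to follow.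
- The face anti to the methyl is also the face syn to the C2 aryl, so the facial preference is contested.
- Comparison: three of four stereocentres would rest on substrate-controlled diastereoselection. The alternative wins on length; the chosen plan wins on how firmly the mechanism fixes C4 and C6.

Key step: step 3

Remark: 2 is taken as a catalogue compound, and the (S)-configured catalyst Rh2(S-PTTL)4 is assumed to deliver the (1S,5R,6S) enantiomer of 5; should the sense of induction be the opposite, the (R)-configured catalyst is used instead.

Step 1
Reactants: 1 ethyl 3-(3,4-dimethoxyphenyl)-3-oxopropanoate; 2 (2E)-3-(3,4-dimethoxyphenyl)prop-2-en-1-ol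
Product: 3 (2E)-3-(3,4-dimethoxyphenyl)prop-2-en-1-yl 3-(3,4-dimethoxyphenyl)-3-oxopropanoate
Conditions: DMAP (0.2 equiv), toluene, reflux, 4 Å molecular sieves in a Soxhlet thimble (removal of EtOH)
Reagents that add atoms: none
Why: Transesterification of a β-keto ester under DMAP catalysis, which runs through the acylketene or acylpyridinium species and is driven by removal of ethanol. The neutral medium spares the acid-sensitive, electron-rich allylic alcohol, and the E alkene is not touched.

Step 2
Reactants: 3 (2E)-3-(3,4-dimethoxyphenyl)prop-2-en-1-yl 3-(3,4-dimethoxyphenyl)-3-oxopropanoate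
Product: 4 (2E)-3-(3,4-dimethoxyphenyl)prop-2-en-1-yl 2-diazo-3-(3,4-dimethoxyphenyl)-3-oxopropanoate
Conditions: p-ABSA (1.1 equiv), Et3N (1.5 equiv), MeCN, 0 °C to rt
Reagents that add atoms: 4-acetamidobenzenesulfonyl azide (p-ABSA), CC(=O)Nc1ccc(cc1)S(=O)(=O)N=[N+]=[N-]
Why: Regitz diazo transfer to the doubly activated methylene: the ammonium enolate attacks the terminal nitrogen of the sulfonyl azide and the sulfonamide leaves. p-ABSA is chosen as the least shock-sensitive of the common sulfonyl azides; the acceptor/acceptor diazo compound 4 is not heated or distilled and is used promptly.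

Step 3
Reactants: 4 (2E)-3-(3,4-dimethoxyphenyl)prop-2-en-1-yl 2-diazo-3-(3,4-dimethoxyphenyl)-3-oxopropanoate
Product: 5 (1S,5R,6S)-1-(3,4-dimethoxybenzoyl)-6-(3,4-dimethoxyphenyl)-3-oxabicyclo[3.1.0]hexan-2-one (6-exo-aryl)
Conditions: Rh2(S-PTTL)4 (1 mol%), CH2Cl2, 4 Å MS, 0 °C to rt, slow addition of 4; filtration through neutral alumina
Reagents that add atoms: none
Why: Rh2(S-PTTL)4 takes up the diazo carbon of 4, dinitrogen leaves, and the electrophilic rhodium carbene at C3 adds to the electron-rich tethered alkene in one asynchronous but concerted event that forms C3–C4 and C3–C6. The closest known reaction type is the enantioselective intramolecular cyclopropanation of allylic α-diazo-β-keto esters and diazomalonates with chiral dirhodium tetracarboxylates or monovalent copper bis(oxazoline) complexes. The lactone closes in the 5-exo mode (C3 bonds to the nearer alkene carbon C4, five atoms in the new ring), and the cyclopropane closes as the fused three-membered ring when C3 also bonds to C6. C4 and C6 keep the E geometry of the alkene because the addition is suprafacial, so the C6 aryl ends exo, trans to the lactone CH2; the quaternary C3 has no freedom, since a three-membered ring can only be fused cis to the lactone. The absolute sense, (1S,5R,6S), comes from the alkene face that the chiral carboxylate wall of the catalyst leaves open. The step needs cyclopropanation to win over attack of the keto carbene oxygen on the alkene (formal [3+2] to a dihydrofuran) and over attack on an arene, which the five-atom tether to a very electron-rich alkene should secure. It also needs the donor–acceptor cyclopropane to survive, which is why a weakly Lewis-acidic dirhodium carboxylate, a non-ionising solvent, low temperature and isolation over neutral alumina are chosen.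

Step 4
Reactants: 5 (1S,5R,6S)-1-(3,4-dimethoxybenzoyl)-6-(3,4-dimethoxyphenyl)-3-oxabicyclo[3.1.0]hexan-2-one
Product: 6 (3S,4R)-3-(3,4-dimethoxybenzoyl)-4-[(R)-(3,4-dimethoxyphenyl)(hydroxy)methyl]oxolan-2-one
Conditions: Yb(OTf)3 (10 mol%), THF–H2O (10:1), 0 °C; pH 7 phosphate buffer
Reagents that add atoms: water, O
Why: Lewis acid-assisted opening of a donor–acceptor cyclopropane of SN2 type (homo-conjugate addition): Yb(OTf)3 chelates the ketone and lactone carbonyls and polarises C3–C6, and water attacks C6 from the side opposite to C3, so C6 is inverted to R while C4 is untouched. The freed C3 is a β-keto lactone carbon and settles by enolisation in the trans arrangement (3S). Low temperature, a large excess of water and a buffered work-up are meant to keep ionisation to the benzylic cation and closure by the aroyl oxygen (Cloke–Wilson rearrangement) behind.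

Step 5
Reactants: 6 (3S,4R)-3-(3,4-dimethoxybenzoyl)-4-[(R)-(3,4-dimethoxyphenyl)(hydroxy)methyl]oxolan-2-one
Product: 7 (3S,4R)-4-[(R)-(tert-butyldimethylsilyloxy)(3,4-dimethoxyphenyl)methyl]-3-(3,4-dimethoxybenzoyl)oxolan-2-one
Conditions: TBSCl (1.5 equiv), imidazole (3 equiv), DMF, rt
Reagents that add atoms: tert-butyldimethylsilyl chloride (TBSCl), CC(C)(C)[Si](C)(C)Cl
Why: Imidazole-promoted silyl ether formation at the secondary benzylic hydroxyl; it keeps the C6 oxygen away from the neighbouring ketone and from the later acid step. A silyl enol ether formed at the β-keto lactone would revert on aqueous work-up, and C3 stays in the stable trans arrangement.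

Step 6
Reactants: 7 (3S,4R)-4-[(R)-(tert-butyldimethylsilyloxy)(3,4-dimethoxyphenyl)methyl]-3-(3,4-dimethoxybenzoyl)oxolan-2-one
Product: 8 (2R,3R)-2-[(R)-(tert-butyldimethylsilyloxy)(3,4-dimethoxyphenyl)methyl]-3-[(3,4-dimethoxyphenyl)(hydroxy)methyl]butane-1,4-diol (both epimers at the new carbinol carbon)
Conditions: LiAlH4 (3 equiv), THF, −20 °C to 0 °C; aq. potassium sodium tartrate
Reagents that add atoms: none
Why: Hydride reduction of the aryl ketone to the carbinol and of the lactone to the 1,4-diol; the silyl ether is inert. The new carbinol centre C2 forms without control and is left unassigned because step 7 erases it; C3 is fixed as soon as its two carbonyl groups are reduced.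

Step 7
Reactants: 8 (2R,3R)-2-[(R)-(tert-butyldimethylsilyloxy)(3,4-dimethoxyphenyl)methyl]-3-[(3,4-dimethoxyphenyl)(hydroxy)methyl]butane-1,4-diol
Product: 9 [(2S,3R,4R)-4-[(R)-(tert-butyldimethylsilyloxy)(3,4-dimethoxyphenyl)methyl]-2-(3,4-dimethoxyphenyl)oxolan-3-yl]methanol
Conditions: CSA (10 mol%), CH2Cl2, 4 Å MS, 0 °C; then Et3N
Reagents that add atoms: none
Why: Acid-catalysed dehydrative cycloetherification (SN1): the para-methoxy-stabilised benzylic cation at C2 is captured by the C5 hydroxyl in a five-membered closure, whereas the C7 hydroxyl could only give an oxetane and the hindered, weakly basic silyl ether oxygen at C6 should not ionise. C2 is set here: the aryl takes the face anti to the adjacent CH2OH and to the C4 side chain (2,3-trans), which is the kinetic preference and, the closure being reversible, also the thermodynamic one.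

Step 8
Reactants: 9 [(2S,3R,4R)-4-[(R)-(tert-butyldimethylsilyloxy)(3,4-dimethoxyphenyl)methyl]-2-(3,4-dimethoxyphenyl)oxolan-3-yl]methanol
Product: 10 [(2S,3R,4R)-4-[(R)-(tert-butyldimethylsilyloxy)(3,4-dimethoxyphenyl)methyl]-2-(3,4-dimethoxyphenyl)oxolan-3-yl]methyl 4-methylbenzenesulfonate
Conditions: TsCl (1.3 equiv), Et3N (2 equiv), DMAP (cat.), CH2Cl2, 0 °C to rt
Reagents that add atoms: 4-methylbenzenesulfonyl chloride (TsCl), Cc1ccc(cc1)S(=O)(=O)Cl
Why: Sulfonylation of the only free hydroxyl, a primary one (tosylate formation); no stereocentre is involved.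

Step 9
Reactants: 10 [(2S,3R,4R)-4-[(R)-(tert-butyldimethylsilyloxy)(3,4-dimethoxyphenyl)methyl]-2-(3,4-dimethoxyphenyl)oxolan-3-yl]methyl 4-methylbenzenesulfonate
Product: 11 tert-butyl{(R)-(3,4-dimethoxyphenyl)[(3R,4S,5S)-5-(3,4-dimethoxyphenyl)-4-methyloxolan-3-yl]methoxy}dimethylsilane
Conditions: LiBHEt3 (3 equiv), THF, 0 °C to rt
Reagents that add atoms: none
Why: SN2 displacement of the primary tosylate by hydride from LiBHEt3, the usual reagent for β-branched primary sulfonates; silyl ether, aryl ethers and the ring are inert.

Step 10
Reactants: 11 tert-butyl{(R)-(3,4-dimethoxyphenyl)[(3R,4S,5S)-5-(3,4-dimethoxyphenyl)-4-methyloxolan-3-yl]methoxy}dimethylsilane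
Product: 12 (R)-(3,4-dimethoxyphenyl)[(3R,4S,5S)-5-(3,4-dimethoxyphenyl)-4-methyloxolan-3-yl]methanol
Conditions: TBAF (1.5 equiv), THF, 0 °C to rt
Reagents that add atoms: none
Why: Fluoride-induced cleavage of the Si–O bond (desilylation). The basic, non-ionising medium leaves the acid-sensitive benzylic carbinol and the benzylic ring ether intact, and all four stereocentres stay as set.

## Compound list

1 | ethyl 3-(3,4-dimethoxyphenyl)-3-oxopropanoate | CCOC(=O)CC(=O)c1ccc(OC)c(OC)c1 | starting material
2 | (2E)-3-(3,4-dimethoxyphenyl)prop-2-en-1-ol | OC/C=C/c1ccc(OC)c(OC)c1 | starting material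
3 | (2E)-3-(3,4-dimethoxyphenyl)prop-2-en-1-yl 3-(3,4-dimethoxyphenyl)-3-oxopropanoate | COc1ccc(/C=C/COC(=O)CC(=O)c2ccc(OC)c(OC)c2)cc1OC | intermediate
4 | (2E)-3-(3,4-dimethoxyphenyl)prop-2-en-1-yl 2-diazo-3-(3,4-dimethoxyphenyl)-3-oxopropanoate | COc1ccc(/C=C/COC(=O)C(=[N+]=[N-])C(=O)c2ccc(OC)c(OC)c2)cc1OC | intermediate
5 | (1S,5R,6S)-1-(3,4-dimethoxybenzoyl)-6-(3,4-dimethoxyphenyl)-3-oxabicyclo[3.1.0]hexan-2-one | O=C1OC[C@@H]2[C@@H](c3ccc(OC)c(OC)c3)[C@]12C(=O)c1ccc(OC)c(OC)c1 | intermediate
6 | (3S,4R)-3-(3,4-dimethoxybenzoyl)-4-[(R)-(3,4-dimethoxyphenyl)(hydroxy)methyl]oxolan-2-one | O=C1OC[C@H]([C@@H](O)c2ccc(OC)c(OC)c2)[C@H]1C(=O)c1ccc(OC)c(OC)c1 | intermediate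
7 | (3S,4R)-4-[(R)-(tert-butyldimethylsilyloxy)(3,4-dimethoxyphenyl)methyl]-3-(3,4-dimethoxybenzoyl)oxolan-2-one | O=C1OC[C@H]([C@@H](O[Si](C)(C)C(C)(C)C)c2ccc(OC)c(OC)c2)[C@H]1C(=O)c1ccc(OC)c(OC)c1 | intermediate
8 | (2R,3R)-2-[(R)-(tert-butyldimethylsilyloxy)(3,4-dimethoxyphenyl)methyl]-3-[(3,4-dimethoxyphenyl)(hydroxy)methyl]butane-1,4-diol, both carbinol epimers | OC[C@H]([C@@H](O[Si](C)(C)C(C)(C)C)c1ccc(OC)c(OC)c1)[C@H](CO)C(O)c1ccc(OC)c(OC)c1 | intermediate
9 | [(2S,3R,4R)-4-[(R)-(tert-butyldimethylsilyloxy)(3,4-dimethoxyphenyl)methyl]-2-(3,4-dimethoxyphenyl)oxolan-3-yl]methanol | COc1ccc([C@H]2OC[C@H]([C@@H](O[Si](C)(C)C(C)(C)C)c3ccc(OC)c(OC)c3)[C@@H]2CO)cc1OC | intermediate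
10 | [(2S,3R,4R)-4-[(R)-(tert-butyldimethylsilyloxy)(3,4-dimethoxyphenyl)methyl]-2-(3,4-dimethoxyphenyl)oxolan-3-yl]methyl 4-methylbenzenesulfonate | COc1ccc([C@H]2OC[C@H]([C@@H](O[Si](C)(C)C(C)(C)C)c3ccc(OC)c(OC)c3)[C@@H]2COS(=O)(=O)c2ccc(C)cc2)cc1OC | intermediate
11 | tert-butyl{(R)-(3,4-dimethoxyphenyl)[(3R,4S,5S)-5-(3,4-dimethoxyphenyl)-4-methyloxolan-3-yl]methoxy}dimethylsilane | COc1ccc([C@H]2OC[C@H]([C@@H](O[Si](C)(C)C(C)(C)C)c3ccc(OC)c(OC)c3)[C@@H]2C)cc1OC | intermediate
12 | (R)-(3,4-dimethoxyphenyl)[(3R,4S,5S)-5-(3,4-dimethoxyphenyl)-4-methyloxolan-3-yl]methanol | COc1ccc([C@H]2OC[C@H]([C@@H](O)c3ccc(OC)c(OC)c3)[C@@H]2C)cc1OC | target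

## Step count and least certain steps

Total: 10 steps. Longest linear sequence: 10 steps (from 1 or 2 to 12); the two starting materials meet in step 1.

Step 3 (key step). The most likely failures are incomplete discrimination between the two alkene faces, since acceptor/acceptor carbenes react through early transition states, and opening or rearrangement of the very electron-rich donor–acceptor cyclopropane on the catalyst or during isolation. The fallback builds the same bicycle by a Michael-initiated ring closure under aminocatalysis; it sets out from 1 and comes back at 5. 1 would be brominated (NBS, cat. NH4OAc, Et2O) to ethyl 2-bromo-3-(3,4-dimethoxyphenyl)-3-oxopropanoate F1. F1 and commercial (2E)-3-(3,4-dimethoxyphenyl)prop-2-enal F2 would be joined with a diphenylprolinol trimethylsilyl ether catalyst (the antipode that gives the stated product) and 2,6-lutidine in CH2Cl2 at 0 °C: conjugate addition to the iminium ion, then closure of the enamine on the carbon–bromine bond. This should give ethyl (1S,2S,3R)-1-(3,4-dimethoxybenzoyl)-2-(3,4-dimethoxyphenyl)-3-formylcyclopropane-1-carboxylate F3. NaBH4 at −40 °C would reduce only the aldehyde, and the hydroxymethyl group would close on the cis ester to give 5. The weak point of this detour is the orientation of ester and ketone at the quaternary carbon.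

Step 4. The most likely failure is ionisation at C6 ahead of attack by water, because the veratryl group stabilises the cation strongly; the inversion would then be eroded and the aroyl oxygen could capture the cation. The fallback makes the configuration at C6 independent of the opening; it sets out from 12 and comes back at 12. Steps 5 to 10 would be run on the unseparated material, so that 12 arrives together with its C6 epimer, (S)-(3,4-dimethoxyphenyl)[(3R,4S,5S)-5-(3,4-dimethoxyphenyl)-4-methyloxolan-3-yl]methanol F4. MnO2 in CH2Cl2 would oxidise both benzylic carbinols to one ketone, (3,4-dimethoxyphenyl)[(3R,4S,5S)-5-(3,4-dimethoxyphenyl)-4-methyloxolan-3-yl]methanone F5. A Corey–Bakshi–Shibata reduction (Me-CBS of the handedness that sets C6 as R, BH3·SMe2, THF, −20 °C) would return 12. The ketone must be kept away from base, since C4 is cis to the methyl and could epimerise.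

Step 6. The most likely failures are deprotonation of the acidic C3–H by the hydride, which would leave the ketone untouched as its enolate, and migration of the silyl group from the C6 oxygen to a newly formed alkoxide. The fallback reduces in two stages under less basic conditions; it sets out from 7 and comes back at 8. A Luche reduction (NaBH4, CeCl3·7H2O, MeOH–THF, −40 °C) would reduce the ketone only, giving (3S,4R)-4-[(R)-(tert-butyldimethylsilyloxy)(3,4-dimethoxyphenyl)methyl]-3-[(3,4-dimethoxyphenyl)(hydroxy)methyl]oxolan-2-one F6 as its carbinol epimers. LiBH4 in THF (0 °C to rt) would then open the lactone to 8.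

Step 7. The most likely failures are loss of the silyl group or ionisation at C6, followed by closure of a second ring from the C7 hydroxyl, and closure through carbon (attack of the arene on C6 at the C2 cation) on prolonged contact with acid. The fallback closes the ring by a Williamson etherification with no acid, with C2 set beforehand; it sets out from 7 and comes back at 10.
- Chelation-controlled reduction of 7 with Zn(BH4)2 (Et2O, 0 °C) should give the syn hydroxy lactone (3S,4R)-4-[(R)-(tert-butyldimethylsilyloxy)(3,4-dimethoxyphenyl)methyl]-3-[(S)-(3,4-dimethoxyphenyl)(hydroxy)methyl]oxolan-2-one F7. The syn relation is the one that becomes 2,3-trans in the ring.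
- LiBH4 (THF) would give (2R,3R)-2-[(R)-(tert-butyldimethylsilyloxy)(3,4-dimethoxyphenyl)methyl]-3-[(S)-(3,4-dimethoxyphenyl)(hydroxy)methyl]butane-1,4-diol F8.
- TsCl (2.2 equiv) in pyridine at 0 °C would sulfonylate the two primary hydroxyls to (2R,3R)-2-[(R)-(tert-butyldimethylsilyloxy)(3,4-dimethoxyphenyl)methyl]-3-[(S)-(3,4-dimethoxyphenyl)(hydroxy)methyl]butane-1,4-diyl bis(4-methylbenzenesulfonate) F9.
- NaH in THF would close the C2 alkoxide on C5 (five-membered ring, preferred over the oxetane at C7) with retention at C2, giving 10 directly.

## Further compounds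

F1 | step 3 | ethyl 2-bromo-3-(3,4-dimethoxyphenyl)-3-oxopropanoate (racemic) | CCOC(=O)C(Br)C(=O)c1ccc(OC)c(OC)c1
F2 | step 3 | (2E)-3-(3,4-dimethoxyphenyl)prop-2-enal | O=C/C=C/c1ccc(OC)c(OC)c1
F3 | step 3 | ethyl (1S,2S,3R)-1-(3,4-dimethoxybenzoyl)-2-(3,4-dimethoxyphenyl)-3-formylcyclopropane-1-carboxylate | O=C[C@@H]1[C@@H](c2ccc(OC)c(OC)c2)[C@@]1(C(=O)OCC)C(=O)c1ccc(OC)c(OC)c1
F4 | step 4 | (S)-(3,4-dimethoxyphenyl)[(3R,4S,5S)-5-(3,4-dimethoxyphenyl)-4-methyloxolan-3-yl]methanol | COc1ccc([C@H]2OC[C@H]([C@H](O)c3ccc(OC)c(OC)c3)[C@@H]2C)cc1OC
F5 | step 4 | (3,4-dimethoxyphenyl)[(3R,4S,5S)-5-(3,4-dimethoxyphenyl)-4-methyloxolan-3-yl]methanone | COc1ccc([C@H]2OC[C@H](C(=O)c3ccc(OC)c(OC)c3)[C@@H]2C)cc1OC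
F6 | step 6 | (3S,4R)-4-[(R)-(tert-butyldimethylsilyloxy)(3,4-dimethoxyphenyl)methyl]-3-[(3,4-dimethoxyphenyl)(hydroxy)methyl]oxolan-2-one, both carbinol epimers | O=C1OC[C@H]([C@@H](O[Si](C)(C)C(C)(C)C)c2ccc(OC)c(OC)c2)[C@H]1C(O)c1ccc(OC)c(OC)c1
F7 | step 7 | (3S,4R)-4-[(R)-(tert-butyldimethylsilyloxy)(3,4-dimethoxyphenyl)methyl]-3-[(S)-(3,4-dimethoxyphenyl)(hydroxy)methyl]oxolan-2-one | O=C1OC[C@H]([C@@H](O[Si](C)(C)C(C)(C)C)c2ccc(OC)c(OC)c2)[C@H]1[C@H](O)c1ccc(OC)c(OC)c1
F8 | step 7 | (2R,3R)-2-[(R)-(tert-butyldimethylsilyloxy)(3,4-dimethoxyphenyl)methyl]-3-[(S)-(3,4-dimethoxyphenyl)(hydroxy)methyl]butane-1,4-diol | OC[C@H]([C@@H](O[Si](C)(C)C(C)(C)C)c1ccc(OC)c(OC)c1)[C@H](CO)[C@H](O)c1ccc(OC)c(OC)c1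
F9 | step 7 | (2R,3R)-2-[(R)-(tert-butyldimethylsilyloxy)(3,4-dimethoxyphenyl)methyl]-3-[(S)-(3,4-dimethoxyphenyl)(hydroxy)methyl]butane-1,4-diyl bis(4-methylbenzenesulfonate) | Cc1ccc(cc1)S(=O)(=O)OC[C@H]([C@@H](O[Si](C)(C)C(C)(C)C)c1ccc(OC)c(OC)c1)[C@H](COS(=O)(=O)c1ccc(C)cc1)[C@H](O)c1ccc(OC)c(OC)c1
A1 | alternative 1 | (5S)-5-{[(1S,2R,5S)-5-methyl-2-(propan-2-yl)cyclohexyl]oxy}furan-2(5H)-one | O=C1O[C@@H](C=C1)O[C@H]2C[C@@H](C)CC[C@@H]2C(C)C
A2 | alternative 1 | 4-{chloro[(trimethylsilyl)methoxy]methyl}-1,2-dimethoxybenzene (racemic) | COc1ccc(C(Cl)OC[Si](C)(C)C)cc1OC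
A3 | alternative 1 | cis-fused 8-exo-(3,4-dimethoxyphenyl)-4-exo-[(1S,2R,5S)-menthyloxy]-3,7-dioxabicyclo[3.3.0]octan-2-one (configuration as in the SMILES) | COc1ccc([C@H]2OC[C@H]3[C@@H]2C(=O)O[C@@H]3O[C@H]2C[C@@H](C)CC[C@@H]2C(C)C)cc1OC
A4 | alternative 2 | 3-{[(1S)-1-(3,4-dimethoxyphenyl)prop-2-en-1-yl]oxy}-N,N-dimethylpropanamide | COc1ccc([C@H](C=C)OCCC(=O)N(C)C)cc1OC
A5 | alternative 2 | (1S,2S,5R)-2-(3,4-dimethoxyphenyl)-3-oxabicyclo[3.2.0]heptan-6-one | COc1ccc([C@H]2OC[C@H]3[C@@H]2CC3=O)cc1OC
A6 | alternative 3 | 4-[(1S)-1-{[3-(3,4-dimethoxyphenyl)prop-2-yn-1-yl]oxy}prop-2-en-1-yl]-1,2-dimethoxybenzene | COc1ccc([C@H](C=C)OCC#Cc2ccc(OC)c(OC)c2)cc1OC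
A7 | alternative 3 | (2S,3S,4Z)-2-(3,4-dimethoxyphenyl)-4-[(3,4-dimethoxyphenyl)methylidene]-3-methyloxolane | COc1ccc([C@H]2OC/C(=C\c3ccc(OC)c(OC)c3)[C@@H]2C)cc1OC
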